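**Retrosynthetic overview**
- The target is unmasked last from its 5,7-bis-tosylate; the prenyl ether and both methyl ethers are already in place and survive aqueous base.
- Key disconnection, C3–C4: the A-ring aldehyde carbon (C4) is used as an acyl anion (carbene-derived Breslow intermediate) and acylated by the ester carbon (C3). Two carbonyl carbons are joined and the flavonol is formed directly at the right oxidation level.
- The O1–C2 bond is made beforehand by Mitsunobu etherification of a salicylaldehyde with a mandelate.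
- A-ring piece: iretol is formylated, then 4,6-ditosylated. B-ring piece: methyl 4-hydroxymandelate is prenylated.
- Ring order: rings A and B are bought as arenes; the pyranone C ring is the only ring formed (step 5).

Assumption: the target has no stereocentre and its only acyclic alkene has two identical methyl groups, so the given SMILES is already the single stereoisomer. Compounds 4, 6 and 7 are used as racemates because their one stereocentre is erased in step 5. Iretol and methyl 4-hydroxymandelate are taken as catalogue chemicals.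

**Step 1**
Reactants: 1 2-methoxybenzene-1,3,5-triol (iretol)
Product: 2 2,4,6-trihydroxy-3-methoxybenzaldehyde
Conditions: POCl3, DMF, EtOAc, 0 °C to rt; then H2O, 60 °C
Reagents that add atoms: N,N-dimethylformamide CN(C)C=O; water O
Why: Vilsmeier–Haack formylation of a phloroglucinol-type ring; the two free ring positions of 1 are equivalent by symmetry, so only one mono-aldehyde can form.

**Step 2**
Reactants: 2 2,4,6-trihydroxy-3-methoxybenzaldehyde
Product: 3 4-formyl-5-hydroxy-6-methoxy-1,3-phenylene bis(4-methylbenzenesulfonate) (= 2-hydroxy-3-methoxy-4,6-bis(tosyloxy)benzaldehyde)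
Conditions: TsCl (2.05 equiv), K2CO3, acetone, 0 °C to rt
Reagents that add atoms: 4-methylbenzenesulfonyl chloride Cc1ccc(cc1)S(=O)(=O)Cl
Why: Selective O-sulfonylation: the 4-OH (para to CHO, not hydrogen-bonded) and the less hindered ortho 6-OH react, while the 2-OH, flanked by CHO and OMe and chelated to the carbonyl, is expected to stay free on steric and hydrogen-bonding grounds.

**Step 3**
Reactants: 4 methyl 2-hydroxy-2-(4-hydroxyphenyl)acetate (methyl 4-hydroxymandelate, racemic); 5 1-bromo-3-methylbut-2-ene (prenyl bromide)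
Product: 6 methyl 2-hydroxy-2-[4-(3-methylbut-2-en-1-yloxy)phenyl]acetate (racemic)
Conditions: K2CO3, acetone, reflux
Reagents that add atoms: none
Why: Williamson ether synthesis; carbonate deprotonates only the phenol (pKa about 10) and not the secondary alcohol, so prenylation is selective for the aryl oxygen.

**Step 4**
Reactants: 3 4-formyl-5-hydroxy-6-methoxy-1,3-phenylene bis(4-methylbenzenesulfonate); 6 methyl 2-hydroxy-2-[4-(3-methylbut-2-en-1-yloxy)phenyl]acetate
Product: 7 methyl 2-[2-formyl-6-methoxy-3,5-bis(tosyloxy)phenoxy]-2-[4-(3-methylbut-2-en-1-yloxy)phenyl]acetate (racemic)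
Conditions: PPh3, DIAD, THF, 0 °C to rt
Reagents that add atoms: none
Why: Mitsunobu etherification of the acidic, chelated phenol with the activated secondary benzylic α-hydroxy ester (SN2 at the carbinol carbon); the new stereocentre is racemic and is erased in step 5.

**Step 5**
Reactants: 7 methyl 2-[2-formyl-6-methoxy-3,5-bis(tosyloxy)phenoxy]-2-[4-(3-methylbut-2-en-1-yloxy)phenyl]acetate
Product: 9 3,8-dimethoxy-2-[4-(3-methylbut-2-en-1-yloxy)phenyl]-4-oxo-4H-chromene-5,7-diyl bis(4-methylbenzenesulfonate), via flavonol bis-tosylate 8 (not isolated)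
Conditions: 2-(pentafluorophenyl)-6,7-dihydro-5H-pyrrolo[2,1-c][1,2,4]triazolium BF4 (20 mol %), i-Pr2NEt (2 equiv), THF, 45 °C, Ar; then K2CO3, MeI, DMF, rt
Reagents that add atoms: iodomethane CI
Why: Proposed new method: the carbene adds to the electron-poor aryl aldehyde of 7 to give a Breslow intermediate (acyl anion at C4) that attacks the α-aryloxy-activated methyl ester in a 6-exo-trig mode, and loss of methoxide and of the carbene gives 8 as its 3,4-diketo tautomer, which enolises irreversibly to the aromatic 3-hydroxyflavone and is trapped as its salt and O-methylated in the same pot (only 3-OH is free); the weak amine base keeps the competing reversible ester-enolate aldol onto the aldehyde low, and the closest known reaction types are the NHC-catalysed intramolecular crossed benzoin of 2-(2-oxoalkoxy)benzaldehydes to chroman-4-ones and the NHC-catalysed intramolecular aldehyde–nitrile coupling to 3-aminochromones.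

**Step 6**
Reactants: 9 3,8-dimethoxy-2-[4-(3-methylbut-2-en-1-yloxy)phenyl]-4-oxo-4H-chromene-5,7-diyl bis(4-methylbenzenesulfonate)
Product: 10 5,7-dihydroxy-3,8-dimethoxy-2-[4-(3-methylbut-2-en-1-yloxy)phenyl]-4H-chromen-4-one (target)
Conditions: 2 M aq. KOH, THF, 50 °C; then 1 M HCl to pH 5, 0 °C
Reagents that add atoms: none
Why: Alkaline hydrolysis of the two aryl sulfonates by hydroxide attack at sulfur (S–O cleavage; methanol is avoided so that no methyl tosylate can re-methylate the phenoxides), while the prenyl ether, both methyl ethers and the 3-methoxyflavone core tolerate aqueous base and brief acidification to pH 5.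

**Compound list**
1 | 2-methoxybenzene-1,3,5-triol (iretol) | COc1c(O)cc(O)cc1O | starting material
2 | 2,4,6-trihydroxy-3-methoxybenzaldehyde | COc1c(O)cc(O)c(C=O)c1O | intermediate
3 | 4-formyl-5-hydroxy-6-methoxy-1,3-phenylene bis(4-methylbenzenesulfonate) | COc1c(O)c(C=O)c(OS(=O)(=O)c2ccc(C)cc2)cc1OS(=O)(=O)c1ccc(C)cc1 | intermediate
4 | methyl 2-hydroxy-2-(4-hydroxyphenyl)acetate (racemic) | COC(=O)C(O)c1ccc(O)cc1 | starting material
5 | 1-bromo-3-methylbut-2-ene (prenyl bromide) | CC(C)=CCBr | starting material
6 | methyl 2-hydroxy-2-[4-(3-methylbut-2-en-1-yloxy)phenyl]acetate (racemic) | COC(=O)C(O)c1ccc(OCC=C(C)C)cc1 | intermediate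
7 | methyl 2-[2-formyl-6-methoxy-3,5-bis(tosyloxy)phenoxy]-2-[4-(3-methylbut-2-en-1-yloxy)phenyl]acetate (racemic) | COC(=O)C(Oc1c(OC)c(OS(=O)(=O)c2ccc(C)cc2)cc(OS(=O)(=O)c2ccc(C)cc2)c1C=O)c1ccc(OCC=C(C)C)cc1 | intermediate
8 | 3-hydroxy-8-methoxy-2-[4-(3-methylbut-2-en-1-yloxy)phenyl]-4-oxo-4H-chromene-5,7-diyl bis(4-methylbenzenesulfonate) | Oc1c(-c2ccc(OCC=C(C)C)cc2)oc2c(OC)c(OS(=O)(=O)c3ccc(C)cc3)cc(OS(=O)(=O)c3ccc(C)cc3)c2c1=O | intermediate
9 | 3,8-dimethoxy-2-[4-(3-methylbut-2-en-1-yloxy)phenyl]-4-oxo-4H-chromene-5,7-diyl bis(4-methylbenzenesulfonate) | COc1c(-c2ccc(OCC=C(C)C)cc2)oc2c(OC)c(OS(=O)(=O)c3ccc(C)cc3)cc(OS(=O)(=O)c3ccc(C)cc3)c2c1=O | intermediate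
10 | 5,7-dihydroxy-3,8-dimethoxy-2-[4-(3-methylbut-2-en-1-yloxy)phenyl]-4H-chromen-4-one | COc1c(-c2ccc(OCC=C(C)C)cc2)oc2c(OC)c(O)cc(O)c2c1=O | target

**Totals**
Total step count: 6. Longest linear sequence: 5 steps (steps 1, 2, 4, 5, 6); step 3 is the side branch.

**Three steps most likely to fail**

Step 5 (ring closure by acylation of the Breslow intermediate). The ester is an untested acceptor for this acyl anion, the aldehyde is flanked by two ortho substituents, and the ester enolate can add reversibly to the aldehyde. The fallback sets out from 7 and comes back at 8. Both carbonyl groups of 7 are reduced with DIBAL-H (CH2Cl2, −78 °C) to the diol 4-(hydroxymethyl)-5-{2-hydroxy-1-[4-(3-methylbut-2-en-1-yloxy)phenyl]ethoxy}-6-methoxy-1,3-phenylene bis(4-methylbenzenesulfonate) F1. Both alcohols are then oxidised with Dess–Martin periodinane to the dialdehyde 4-formyl-6-methoxy-5-{2-oxo-1-[4-(3-methylbut-2-en-1-yloxy)phenyl]ethoxy}-1,3-phenylene bis(4-methylbenzenesulfonate) F2. The ring is closed by the precedented NHC-catalysed intramolecular crossed benzoin between the two aldehydes, giving the dihydroflavonol 3-hydroxy-8-methoxy-2-[4-(3-methylbut-2-en-1-yloxy)phenyl]-4-oxochromane-5,7-diyl bis(4-methylbenzenesulfonate) F3. Either acyloin regioisomer equilibrates through the same enediol, so the direction of the benzoin does not matter. F3 is dehydrogenated with air and K2CO3 in DMF to flavonol 8, which is methylated as in the second stage of step 5.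

Step 2 (which ortho hydroxyl stays free). If the 6-OH and 2-OH are not well differentiated, the fallback sets out from 1 and comes back at 3 by reversing the order of the two operations. Iretol is ditosylated first; the unhindered 5-OH and one of the two equivalent OMe-flanked hydroxyls react, giving 5-hydroxy-4-methoxy-1,3-phenylene bis(4-methylbenzenesulfonate) F4. The single C–H ortho to its free phenol is then formylated by the ortho-specific MgCl2/Et3N/paraformaldehyde method (MeCN, reflux). This gives 3 with the position of the free hydroxyl fixed by construction.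

Step 4 (Mitsunobu reaction on a hindered, doubly ortho-substituted phenol). The fallback sets out from 6 and comes back at 7 by switching from redox condensation to phenoxide alkylation. Appel bromination of 6 (CBr4, PPh3, CH2Cl2, 0 °C) gives methyl 2-bromo-2-[4-(3-methylbut-2-en-1-yloxy)phenyl]acetate F5. This highly reactive α-bromo ester alkylates the potassium phenoxide of 3 (K2CO3, DMF, rt) in an SN2 reaction to give 7.

**Further compounds**
F1 | step 5 | 4-(hydroxymethyl)-5-{2-hydroxy-1-[4-(3-methylbut-2-en-1-yloxy)phenyl]ethoxy}-6-methoxy-1,3-phenylene bis(4-methylbenzenesulfonate) (racemic) | OCC(Oc1c(OC)c(OS(=O)(=O)c2ccc(C)cc2)cc(OS(=O)(=O)c2ccc(C)cc2)c1CO)c1ccc(OCC=C(C)C)cc1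
F2 | step 5 | 4-formyl-6-methoxy-5-{2-oxo-1-[4-(3-methylbut-2-en-1-yloxy)phenyl]ethoxy}-1,3-phenylene bis(4-methylbenzenesulfonate) (racemic) | O=CC(Oc1c(OC)c(OS(=O)(=O)c2ccc(C)cc2)cc(OS(=O)(=O)c2ccc(C)cc2)c1C=O)c1ccc(OCC=C(C)C)cc1
F3 | step 5 | 3-hydroxy-8-methoxy-2-[4-(3-methylbut-2-en-1-yloxy)phenyl]-4-oxochromane-5,7-diyl bis(4-methylbenzenesulfonate) (racemic mixture of diastereomers) | OC1C(c2ccc(OCC=C(C)C)cc2)Oc2c(OC)c(OS(=O)(=O)c3ccc(C)cc3)cc(OS(=O)(=O)c3ccc(C)cc3)c2C1=O
F4 | step 2 | 5-hydroxy-4-methoxy-1,3-phenylene bis(4-methylbenzenesulfonate) | COc1c(O)cc(OS(=O)(=O)c2ccc(C)cc2)cc1OS(=O)(=O)c1ccc(C)cc1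
F5 | step 4 | methyl 2-bromo-2-[4-(3-methylbut-2-en-1-yloxy)phenyl]acetate (racemic) | COC(=O)C(Br)c1ccc(OCC=C(C)C)cc1
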